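**Retrosynthetic overview**
1. The two aldehydes come last from a macrocyclic bis-Weinreb amide. The nine-membered ring is closed just before that, at C7–C8, by B-alkyl Suzuki coupling of a hydroborated C1-vinyl group with an (E)-C7 vinyl iodide.
2. The vinyl group and the C1′ arm come from zinc fragmentation of an iodomethyl γ-butyrolactone, which erases the bought stereocentre. C3=C4 comes from an HWE reaction with (E)-4-iodopent-3-enal, and the homoprenyl group from lactone-enolate alkylation.
3. Key disconnection: the C1–C2 bond between the two ring stereocentres, made by a visible-light reductive 6-exo cyclisation of a butenolide onto an ester-tethered phosphono-fumarate built on (S)-5-(hydroxymethyl)furan-2(5H)-one.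
4. Ring order: butenolide (bought) → fused δ-lactone (photochemical step) → δ-lactone opened and γ-lactone fragmented → nine-membered carbocycle (last ring).

Assumption: compounds 1, 2, 4, 7 and 11 are taken as commercial; atom labels follow the target name (2R)-2-[(1S,2S,3E,6E)-2,3-diformyl-7-methylcyclonona-3,6-dien-1-yl]-6-methylhept-5-en-1-yl acetate (ring C1–C9, side chain C1′–C7′).

Step 1
Reactants: 1 glyoxylic acid monohydrate; 2 diethyl {2-[methoxy(methyl)amino]-2-oxoethyl}phosphonate
Product: 3 phosphono-fumaric acid mono-Weinreb amide (E/Z mixture)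
Conditions: piperidine (0.1 equiv), AcOH (0.2 equiv), toluene, 80 °C, Dean–Stark
Reagents that add atoms: none
Why: Knoevenagel condensation of the active-methylene phosphonate with the electrophilic aldehyde; without a metal base the phosphonate is retained, and the alkene geometry is irrelevant because the alkene is consumed in step 3.

Step 2
Reactants: 3 phosphono-fumaric acid mono-Weinreb amide; 4 (S)-5-(hydroxymethyl)furan-2(5H)-one
Product: 5 butenolide phosphono-fumarate ester
Conditions: EDC·HCl, DMAP (5 mol%), CH2Cl2, 0 °C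
Reagents that add atoms: none
Why: Steglich esterification of the primary alcohol under near-neutral conditions, so the base-labile γ-stereocentre of the butenolide (future C9) is not racemised.

Step 3
Reactants: 5 butenolide phosphono-fumarate ester
Product: 6 cis-fused γ/δ-bislactone phosphonate (C1 set; C2 and P–CH epimers)
Conditions: [Ir(ppy)2(dtbbpy)]PF6 (1 mol%), Hantzsch ester (1.3 equiv), AcOH (1 equiv), degassed MeCN (0.02 M), 450 nm LEDs, rt
Reagents that add atoms: none
Why: Proposed new method: a visible-light reductive cyclisation of two tethered Michael acceptors, in which photoreduced Ir(II) transfers one electron only to the triply activated alkene (about −1.3 V against about −2 V for the butenolide), the radical anion (spin on the carbon α to the tether ester, C2) closes 6-exo onto the butenolide β-carbon (C1) and Hantzsch ester reduces and protonates the lactone α-radical; the ester tether on the bought (S) centre can only deliver C2 to its own face, so the new C1–C2 bond is cis to the CH2O bridge and C1 is fixed; the closest known reaction type is the photocatalytic or cathodic reductive cyclisation (electrohydrocyclisation) of tethered bis-enones and bis-enoates, which has not been shown for a butenolide acceptor, a lactone-forming ester tether or a phosphono-fumarate partner.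

Step 4
Reactants: 7 pent-3-yn-1-ol
Product: 9 (E)-4-iodopent-3-en-1-ol, via alkenylzirconocene 8 (not isolated)
Conditions: Cp2Zr(H)Cl (2.3 equiv), THF, 45 °C; then I2, 0 °C
Reagents that add atoms: iodine, II; Schwartz reagent, [H][Zr](Cl)(C1C=CC=C1)C1C=CC=C1 (its atoms stay only in 8)
Why: syn-hydrozirconation (the first equivalent only deprotonates the OH) with excess reagent equilibrates zirconium to the methyl-bearing carbon, and iodinolysis with retention gives the E vinyl iodide.

Step 5
Reactants: 9 (E)-4-iodopent-3-en-1-ol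
Product: 10 (E)-4-iodopent-3-enal
Conditions: Dess–Martin periodinane, NaHCO3, CH2Cl2, 0 °C; used crude
Reagents that add atoms: none
Why: Dess–Martin oxidation under buffered conditions gives the β,γ-unsaturated aldehyde without migration of the double bond.

Step 6
Reactants: 6 cis-fused bislactone phosphonate; 11 5-iodo-2-methylpent-2-ene; 10 (E)-4-iodopent-3-enal
Product: 13 alkylidene bislactone (C2 epimers), via homoprenylated phosphonate 12 (not isolated)
Conditions: LDA (2.1 equiv), THF–DMPU, −78 °C; 11, −78 → −40 °C; then 10, −78 → 0 °C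
Reagents that add atoms: none
Why: in the dianion the γ-lactone enolate is the more reactive site and is alkylated on the convex face, trans to the C1–C2 bond (sets C2′); the surviving phosphonate carbanion then undergoes Horner–Wadsworth–Emmons olefination to the (E)-enamide (C3=C4).

Step 7
Reactants: 13 alkylidene bislactone (C2 epimers)
Product: 14 alkylidene bislactone with the target C2 configuration
Conditions: KHMDS (1.05 equiv), THF, −78 °C; then 2,4,6-trimethylbenzoic acid, −78 °C
Reagents that add atoms: none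
Why: kinetic diastereoselective enolate protonation; both C2 epimers give the same δ-lactone dienolate, and the bulky acid protonates the α-carbon on the convex face of the cis-fused bicycle (anti to the γ-lactone), which places the alkenyl arm on the concave face as the target requires.

Step 8
Reactants: 14 alkylidene bislactone with the target C2 configuration
Product: 15 hydroxymethyl γ-lactone bis-Weinreb amide
Conditions: MeNH(OMe)·HCl (1.5 equiv), AlMe3 (1.5 equiv), CH2Cl2, −20 → 0 °C
Reagents that add atoms: N,O-dimethylhydroxylamine hydrochloride, CNOC.Cl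
Why: Weinreb aminolysis with the aluminium amide; δ-lactones undergo acyl substitution markedly faster than γ-lactones, so only the six-membered lactone should open, and the non-basic reagent leaves C2 untouched.

Step 9
Reactants: 15 hydroxymethyl γ-lactone bis-Weinreb amide
Product: 17 vinyl seco-acid, via iodomethyl lactone 16 (not isolated)
Conditions: I2, PPh3, imidazole, THF, 0 °C → rt; then Zn dust, AcOH, rt
Reagents that add atoms: iodine, II (stays only in 16)
Why: Appel-type iodination of the primary alcohol, then zinc-induced reductive β-elimination of the β-iodo lactone (reverse iodolactonisation) unmasks the C9=C8 vinyl group and the C1′ acid; the bought stereocentre is erased only after it has set C1, C2′ and C2.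

Step 10
Reactants: 17 vinyl seco-acid
Product: 19 primary alcohol, via mixed carbonic anhydride 18 (not isolated)
Conditions: iBuOCOCl, N-methylmorpholine, THF, −15 °C; then NaBH4, H2O, 0 °C
Reagents that add atoms: isobutyl chloroformate, CC(C)COC(=O)Cl (stays only in 18)
Why: mixed-anhydride activation followed by borohydride reduction reduces only the carboxylic acid; Weinreb amides, the enamide and the vinyl iodide are inert to NaBH4.

Step 11
Reactants: 19 primary alcohol
Product: 20 acetate
Conditions: Ac2O, pyridine, DMAP (cat.), CH2Cl2, rt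
Reagents that add atoms: acetic anhydride, CC(=O)OC(C)=O
Why: standard acylation of the only free hydroxyl, done before any aldehyde exists so that no lactol can form.

Step 12
Reactants: 20 acetate
Product: 22 nine-membered bis-Weinreb amide, via B-alkyl-9-BBN 21 (not isolated)
Conditions: 9-BBN (1.5 equiv), THF, rt; then syringe-pump addition to Pd(dppf)Cl2 (15 mol%), AsPh3 (30 mol%), Cs2CO3, DMF/THF/H2O, 2 mM, 40 °C
Reagents that add atoms: 9-BBN, [H]B1C2CCCC1CCC2 (stays only in 21)
Why: 9-BBN hydroborates only the monosubstituted alkene, and the intramolecular B-alkyl Suzuki–Miyaura coupling with the (E)-vinyl iodide closes the ring at C7–C8 with retention of geometry, a closure used for closely related xenicane (E)-cyclononenes; no stereocentre is formed.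

Step 13
Reactants: 22 nine-membered bis-Weinreb amide
Product: 23 target dialdehyde
Conditions: Cp2Zr(H)Cl (3.5 equiv), THF, rt, 15 min; SiO2 work-up
Reagents that add atoms: none
Why: Schwartz reduction of tertiary amides stops at a zirconated hemiaminal that releases the aldehyde only on work-up, so both Weinreb amides become CHO while the acetate survives and the neutral conditions do not epimerise C2.

**Compound list**
1 | glyoxylic acid monohydrate | OC(O)C(=O)O | starting material
2 | diethyl {2-[methoxy(methyl)amino]-2-oxoethyl}phosphonate | CCOP(=O)(OCC)CC(=O)N(C)OC | starting material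
3 | 3-(diethoxyphosphoryl)-4-[methoxy(methyl)amino]-4-oxobut-2-enoic acid (E/Z mixture) | OC(=O)C=C(P(=O)(OCC)OCC)C(=O)N(C)OC | intermediate
4 | (S)-5-(hydroxymethyl)furan-2(5H)-one | O=C1C=C[C@@H](CO)O1 | starting material
5 | [(2S)-5-oxo-2,5-dihydrofuran-2-yl]methyl 3-(diethoxyphosphoryl)-4-[methoxy(methyl)amino]-4-oxobut-2-enoate (E/Z mixture) | O=C1C=C[C@@H](COC(=O)C=C(P(=O)(OCC)OCC)C(=O)N(C)OC)O1 | intermediate
6 | diethyl {1-[(3aS,7aS)-2,5-dioxohexahydro-2H-furo[2,3-c]pyran-4-yl]-2-[methoxy(methyl)amino]-2-oxoethyl}phosphonate (cis-fused; epimers at C4 and at the P-bearing carbon) | O=C1C[C@@H]2[C@@H](COC(=O)C2C(P(=O)(OCC)OCC)C(=O)N(C)OC)O1 | intermediate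
7 | pent-3-yn-1-ol | CC#CCCO | starting material
8 | (E)-alkenylzirconocene chloride from 7 (Zr on the methyl-bearing carbon, H and Zr cis; oxygen also zirconated) | Cl[Zr](C1C=CC=C1)(C1C=CC=C1)OCC/C=C(C)/[Zr](Cl)(C1C=CC=C1)C1C=CC=C1 | intermediate
9 | (E)-4-iodopent-3-en-1-ol | OCC/C=C(C)/I | intermediate
10 | (E)-4-iodopent-3-enal | O=CC/C=C(C)/I | intermediate
11 | 5-iodo-2-methylpent-2-ene | CC(C)=CCCI | starting material
12 | diethyl {2-[methoxy(methyl)amino]-1-[(3R,3aS,7aS)-3-(4-methylpent-3-en-1-yl)-2,5-dioxohexahydro-2H-furo[2,3-c]pyran-4-yl]-2-oxoethyl}phosphonate (epimers at C4 and P–CH) | O=C1[C@H](CCC=C(C)C)[C@@H]2[C@@H](COC(=O)C2C(P(=O)(OCC)OCC)C(=O)N(C)OC)O1 | intermediate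
13 | (2E,5E)-6-iodo-N-methoxy-N-methyl-2-[(3R,3aS,7aS)-3-(4-methylpent-3-en-1-yl)-2,5-dioxohexahydro-2H-furo[2,3-c]pyran-4-yl]hepta-2,5-dienamide (C4 epimers, mainly 4R) | O=C1[C@H](CCC=C(C)C)[C@@H]2[C@@H](COC(=O)C2/C(C(=O)N(C)OC)=C\C/C=C(C)/I)O1 | intermediate
14 | (2E,5E)-6-iodo-N-methoxy-N-methyl-2-[(3R,3aS,4S,7aS)-3-(4-methylpent-3-en-1-yl)-2,5-dioxohexahydro-2H-furo[2,3-c]pyran-4-yl]hepta-2,5-dienamide | O=C1[C@H](CCC=C(C)C)[C@@H]2[C@@H](COC(=O)[C@@H]2/C(C(=O)N(C)OC)=C\C/C=C(C)/I)O1 | intermediate
15 | (2S,3E)-2-[(2S,3R,4R)-2-(hydroxymethyl)-4-(4-methylpent-3-en-1-yl)-5-oxooxolan-3-yl]-3-[(3E)-4-iodopent-3-en-1-ylidene]-N1,N4-dimethoxy-N1,N4-dimethylbutanediamide | O=C1[C@H](CCC=C(C)C)[C@H]([C@@H](CO)O1)[C@H](C(=O)N(C)OC)/C(C(=O)N(C)OC)=C\C/C=C(C)/I | intermediate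
16 | (2S,3E)-2-[(2S,3R,4R)-2-(iodomethyl)-4-(4-methylpent-3-en-1-yl)-5-oxooxolan-3-yl]-3-[(3E)-4-iodopent-3-en-1-ylidene]-N1,N4-dimethoxy-N1,N4-dimethylbutanediamide | O=C1[C@H](CCC=C(C)C)[C@H]([C@@H](CI)O1)[C@H](C(=O)N(C)OC)/C(C(=O)N(C)OC)=C\C/C=C(C)/I | intermediate
17 | (2S,3E)-2-[(3R,4R)-4-carboxy-8-methylnona-1,7-dien-3-yl]-3-[(3E)-4-iodopent-3-en-1-ylidene]-N1,N4-dimethoxy-N1,N4-dimethylbutanediamide | OC(=O)[C@H](CCC=C(C)C)[C@H](C=C)[C@H](C(=O)N(C)OC)/C(C(=O)N(C)OC)=C\C/C=C(C)/I | intermediate
18 | isobutyl carbonic mixed anhydride of acid 17 (same configuration) | CC(C)COC(=O)OC(=O)[C@H](CCC=C(C)C)[C@H](C=C)[C@H](C(=O)N(C)OC)/C(C(=O)N(C)OC)=C\C/C=C(C)/I | intermediate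
19 | (2S,3E)-2-[(3S,4R)-4-(hydroxymethyl)-8-methylnona-1,7-dien-3-yl]-3-[(3E)-4-iodopent-3-en-1-ylidene]-N1,N4-dimethoxy-N1,N4-dimethylbutanediamide | OC[C@H](CCC=C(C)C)[C@H](C=C)[C@H](C(=O)N(C)OC)/C(C(=O)N(C)OC)=C\C/C=C(C)/I | intermediate
20 | (2S,3E)-2-[(3S,4R)-4-(acetoxymethyl)-8-methylnona-1,7-dien-3-yl]-3-[(3E)-4-iodopent-3-en-1-ylidene]-N1,N4-dimethoxy-N1,N4-dimethylbutanediamide | CC(=O)OC[C@H](CCC=C(C)C)[C@H](C=C)[C@H](C(=O)N(C)OC)/C(C(=O)N(C)OC)=C\C/C=C(C)/I | intermediate
21 | B-alkyl-9-BBN adduct of 20 (boron on the terminal carbon C8; configuration unchanged) | CC(=O)OC[C@H](CCC=C(C)C)[C@H](CCB1C2CCCC1CCC2)[C@H](C(=O)N(C)OC)/C(C(=O)N(C)OC)=C\C/C=C(C)/I | intermediate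
22 | (2R)-2-{(1S,2S,3E,6E)-2,3-bis[methoxy(methyl)carbamoyl]-7-methylcyclonona-3,6-dien-1-yl}-6-methylhept-5-en-1-yl acetate | CC(=O)OC[C@H](CCC=C(C)C)[C@@H]1CC/C(C)=C/C/C=C(/C(=O)N(C)OC)[C@H]1C(=O)N(C)OC | intermediate
23 | (2R)-2-[(1S,2S,3E,6E)-2,3-diformyl-7-methylcyclonona-3,6-dien-1-yl]-6-methylhept-5-en-1-yl acetate | CC(=O)OC[C@H](CCC=C(C)C)[C@@H]1CC/C(C)=C/C/C=C(/C=O)[C@H]1C=O | target

**Step count and risks**
Total: 13 steps (11 in the main line, 2 for aldehyde 10). Longest linear sequence: 11 steps (steps 1, 2, 3, 6, 7, 8, 9, 10, 11, 12, 13).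

Step 3 (new photoreductive cyclisation) may give only simple reduction of the activated alkene, or the ester tether may not reach the lactone-forming conformation. The fallback sets out from 5: conjugate addition of HBr (AcOH, 0 °C; bromide adds β to the phosphono-amide carbon) gives the α-bromo ester F1. A classical tin-hydride reductive radical cyclisation of this α-halo ester (Bu3SnH, AIBN, benzene, 80 °C, slow addition) closes the same 6-exo ring, and the route is rejoined at 6.

Step 8 (selective aminolysis of the δ-lactone) may also open the γ-lactone or epimerise C2. The fallback sets out from 14 and cleaves the δ-lactone at its alkyl C–O bond instead: MgI2 (toluene/MeCN, 60 °C) attacks the primary CH2–O carbon by SN2 and gives the iodo acid F2. Carbodiimide coupling of F2 with MeNH(OMe)·HCl then gives 16, which is taken on with zinc as in step 9.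

Step 12 (nine-membered ring closure) may give oligomers or protodeboronation. The fallback sets out from 20: hydroboration–oxidation (9-BBN; NaBO3·4H2O) gives the primary alcohol F3, and I2/PPh3/imidazole gives the primary iodide F4. Zinc dust with LiCl (THF, 25 °C) inserts only into the alkyl C–I bond to give the alkylzinc iodide F5, which is added slowly to Pd(OAc)2/SPhos for an intramolecular Negishi coupling that comes back at 22.

**Further compounds**
F1 | step 3 | [(2S)-5-oxo-2,5-dihydrofuran-2-yl]methyl 2-bromo-3-(diethoxyphosphoryl)-4-[methoxy(methyl)amino]-4-oxobutanoate | O=C1C=C[C@@H](COC(=O)C(Br)C(P(=O)(OCC)OCC)C(=O)N(C)OC)O1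
F2 | step 8 | (2S,3E)-2-[(2S,3S,4R)-2-(iodomethyl)-4-(4-methylpent-3-en-1-yl)-5-oxooxolan-3-yl]-6-iodo-3-[methoxy(methyl)carbamoyl]hepta-3,6-dienoic acid | O=C1[C@H](CCC=C(C)C)[C@H]([C@@H](CI)O1)[C@H](C(O)=O)/C(C(=O)N(C)OC)=C\C/C=C(C)/I
F3 | step 12 | primary alcohol from anti-Markovnikov hydration of the vinyl group of 20 (C8–OH) | CC(=O)OC[C@H](CCC=C(C)C)[C@H](CCO)[C@H](C(=O)N(C)OC)/C(C(=O)N(C)OC)=C\C/C=C(C)/I
F4 | step 12 | primary iodide corresponding to F3 (C8–I) | CC(=O)OC[C@H](CCC=C(C)C)[C@H](CCI)[C@H](C(=O)N(C)OC)/C(C(=O)N(C)OC)=C\C/C=C(C)/I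
F5 | step 12 | alkylzinc iodide corresponding to F4 (C8–ZnI) | CC(=O)OC[C@H](CCC=C(C)C)[C@H](CC[Zn]I)[C@H](C(=O)N(C)OC)/C(C(=O)N(C)OC)=C\C/C=C(C)/I
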